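What share of the Z charged in the epsilon run has become L at 54 min, and how do [J] and [X] steer the opening rate?

| flask | Z | J | X | time |
|---|---|---|---|---|
| alpha | 0.150 M | 0.375 M | 0.00450 M |  |
| theta | 0.220 M | 0.375 M | 0.00450 M |  |
| eta | 0.150 M | 0.375 M | 0.00900 M |  |
| delta | 0.150 M | 0.190 M | 0.00450 M |  |
| epsilon | 0.310 M | 0.375 M | 0.00450 M | 54 min |

- alpha run (time / min: [L] / M): 2.2: 0.0053; 4.1: 0.0124; 7.8: 0.0253; 15: 0.0402; 28: 0.0727; 54: 0.1118
- theta run (time / min: [L] / M): 2.2: 0.0065; 4.1: 0.0166; 7.8: 0.0305; 15: 0.0503; 28: 0.0884; 54: 0.1527
- eta run (time / min: [L] / M): 2.2: 0.0110; 4.1: 0.0217; 7.8: 0.0431; 15: 0.0747; 28: 0.1144; 54: 0.1449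
- delta run (time / min: [L] / M): 2.2: 0.0071; 4.1: 0.0100; 7.8: 0.0160; 15: 0.0345; 28: 0.0643; 54: 0.0998

(standard deviation of a reading: 0.002 M)

1. how the opening rate goes with [J] round the charge of the alpha run: the exponent of the rate at two percent of Z gone to L
2. how the opening rate goes with [X] round the charge of the alpha run: the exponent of the rate at two percent of Z gone to L
3. L in the epsilon run at 54 min, as a share of the Z charged

- Overall: Z + J -> L, with X as catalyst.
- Constant volume, constant temperature.
- A reading of a species includes what of it is bound.
- "The second partner" is J.
- An order is taken over about fifteen percent of the charge, up and down.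

- [X] needs no fine reckoning for the share, because epsilon carries 0.00450 M, the same charge as alpha and theta. For its exponent, the eta reading at 15 min over the alpha one, with twice the [X], gives 0.894.
- [J] starts equal in epsilon and alpha. Delta, with about half the [J], gives an exponent of 0.225 at 15 min, with a scatter of 0.121. That is an average across the two charges and over the time up to that reading, not the opening exponent asked.
- [Z] is what differs, so the number to know is how the rate bends with it. Take rate = V[Z]/(K + [Z]), with [J] and [X] left out of the law. The order in Z is then K/(K + [Z]), and K ln([Z]₀/[Z]) + [L] = Vt.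
- Alpha and theta at 54 min give the bend concentration K, the Michaelis constant of this flask, the [Z] at which the rate stands midway to its ceiling: 0.223 M. They also give the reach Vt, 0.417 M. On this rule, the order in Z opens at 0.598 in alpha and 0.418 in epsilon.
- K is poorly held. One standard deviation on the alpha reading moves it to 0.164 M.
- Newton steps for epsilon, starting from 0.155 M, give 0.199 M, then 0.195 M, which is 63.0% of the charge. Reckoned anew with the shifted K and the reach that goes with it, this [L] moves by about 0.00467 M.
- This estimate leans high, because at that [L] the [J] of epsilon is reckoned at 0.180 M, lower than the 0.222 M reckoned from the theta reading at 54 min, and delta, charged with less [J], reads less L than alpha at 54 min.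
- The forecast gives 0.28, 0.93 and 60%, holding that "J is therefore nearly saturating", and its share stands lower than this reckoning.
- The simulation gives 59.9% for epsilon, with opening exponents −0.037 in [J] and 0.93 in [X]; a power law fitted over all runs has a best order in [J] of 0.21.

    X + Z → Xa + G (32.04 M⁻¹ min⁻¹)
    Xa + J → L + X (4.680 M⁻¹ min⁻¹)
    X + J ⇌ XJ, settled at all times (8.590 M⁻¹)

- Put into the rule with K, the epsilon result amounts to a reach of 0.389 M, which is 93.4% of the 0.417 M reckoned from the alpha reading. The same K and reach put a quarter of the Z in theta at 15.4 min, and the theta run reaches it at 15.8 min.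

The runs stem from a simulated flask on assumed constants; noise was put on by code.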